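Its constants are those of an exercise; the result is computed.

Watch the crystals in this flask rather than the substrate when the run is repeated.

substrate 0.25 M; reagent in the second phase 1.80 equiv; time 80 min; volume of the second phase over the first 1.0

    reagent in the reaction phase ⇌ reagent in the second phase, rate k1*([reagent in the reaction phase] - [reagent in the second phase]/K1) per volume of the first phase (K1 = 0.42, k1 = 0.0095 min⁻¹)
    substrate + reagent in the reaction phase → target (k2 = 3.1 M⁻¹ min⁻¹)
    target ⇌ product in the second phase, rate k3*([target] - [product in the second phase]/K3) per volume of the first phase (K3 = 0.53, k3 = 0.0033 min⁻¹)
    target → decomposed product (k4 = 0.012 min⁻¹)
    reagent in the reaction phase → decomposed reagent (k5 = 0.0049 min⁻¹)
    2 reagent in the reaction phase → homo dimer (k6 = 0.017 M⁻¹ min⁻¹)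
    crystals ⇌ target, rate k7*(cs7 - [target]) while solid is left; crystals form when [target] > cs7 (cs7 = 47 mM, k7 = 1.4 min⁻¹)

- amounts and yields of target count product in the second phase and crystals too
- where a step has two of a species, its rate is k times that concentration squared, and two are used at each turn
- in the second phase: reagent in the second phase, product in the second phase; everything else is in the first
- charges count per volume of the first phase; a concentration in a rate is the amount of a species over the volume of its own phase; every rate counts per litre of the first phase
- given per volume of solution although it is solid: crystals
- run time (flask): 80 min

* how much target and product in the second phase and crystals together there is at 80 min, in percent of the substrate charged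
* the change that raises the amount of target and product in the second phase and crystals together at 80 min, in percent of the substrate charged most ("none" if none brings more than 2 percentage points) (north-east / south-east / east / north / none)
* amount of target and product in the second phase and crystals together at 80 min, in percent of the substrate charged, after south-east

- north-east: doubling the transfer coefficient of step 1, all else as stated
- south-east: doubling the dissolution coefficient of step 7, all else as stated
- east: doubling the amount of reagent in the second phase, all else as stated
- north: doubling the solubility in step 7, all else as stated

Two chemists argue over this flask before the run, and they share a start. Reagent in the second phase crosses with a lifetime of 44.2 min, while reagent in the reaction phase has a half-life against the charged substrate of 0.894 min. That is far shorter, so while substrate is plentiful the reagent is taken as it arrives and the crossing is the rate-limiting step. On this reckoning one charge has crossed by 35.9 min. On the same reckoning the crossing delivers 1.51 charges by 80 min, more than the substrate needs, so substrate is the limiting reagent.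

The first chemist counts half-lives. Dissolved target has a half-life of 57.8 min. Taking the making as even, he reckons that the average target waits 62.1 min, and that 47.5% of the charge survives.

The second chemist answers that solution holds target up to 18.8% of the charge, less than the charge, and that target beyond this comes out as crystals, which decomposition does not touch. She reckons that solution fills in about 4.62 min. From then on, while crystals stand, she takes the loss as steady, and she names it the leak, the fraction of the charge lost per minute while crystals stand, which is the decomposition constant times solubility over substrate charged: 0.00226 min⁻¹. Counted over the full 80 min, the leak takes 18.1% on her reckoning and leaves 81.9%.

I reckon with her. Faster crossing, more reagent and faster dissolving leave the leak as it is, whereas north doubles it, to a loss of 36.2%, so I expect no useful change.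

The forecast, on her side, gives 82%, none as the best change and 82.2% after south-east, holding that “Faster transfer, more reagent or faster dissolution hardly change that loss”.

The simulation gives 82.3%, none as the best change, and 82.5% after south-east. The first chemist's ground lies late in this same flask: at 800 min its crystals stand at 0% and its target, all forms counted, at 2.42%. In the neighbour flask with 0.42 M of substrate, the leak drops to 0.00134 min⁻¹, which over 80 min comes to 10.7%, and that neighbour ends with 11.1% as decomposed product.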